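The route rests on cutting the α-methylene-γ-lactone ring at O–C6 and C7–C11. C6 is allylic to the C4=C5 double bond of the ten-membered ring, so both bonds can be made at once by a palladium-catalysed (3+2) heteroannulation of a C4=C5–C6=C7 diene with 2-bromoacrylic acid: the vinyl carbon adds to C7 and the carboxylate closes on the resulting π-allyl at C6. The precursor is an acyclic (Z,E)-diene whose only stereocentre, C8 (set by asymmetric methallylboration), relays to C7 and C6. C3 then comes from a catalytic allylation, the ten-membered ring from ring-closing metathesis at C1=C10, and the epoxide from C8-hydroxyl-directed epoxidation.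

Key step: step 6

Remark on numbering and materials: germacrane numbering is used throughout. C1–C10 form the ten-membered ring (C1/C10 epoxide, C3 and C8 acyloxy, C4=C5, C6 lactone oxygen, C7). C11/C12/C13 are the methylene lactone carbons; C14 and C15 are the methyls on C10 and C4. The target is (1R,3S,4Z,6R,7R,8R,10S) with a (2R)-2-methylbutanoate and a (Z)-2-methylbut-2-enoate (angelate). Assumption: 2-bromoacrylic acid, (R)-2-methylbutanoic acid, angelic acid, 3-(trimethylsilyl)propynal and (+)-Ipc2BOMe are taken as commercial.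

Step 1
Reactants: 1 propargyl alcohol
Product: 3 (Z)-3-iodo-2-methylprop-2-en-1-ol, via oxamagnesole 2 (not isolated)
Conditions: MeMgBr (2.5 equiv), CuI (10 mol%), THF, −10 °C → rt; then I2, −10 °C
Reagents that add atoms: methylmagnesium bromide C[Mg]Br; iodine II
Why: Copper-catalysed anti-carbomagnesiation of the propargylic alkoxide puts methyl on the internal carbon and gives the chelated (Z)-alkenylmagnesium 2, whose iodinolysis with retention leaves iodine cis to CH2OH, the geometry needed later for the cis C4=C5 bond.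

Step 2
Reactants: 3 (Z)-3-iodo-2-methylprop-2-en-1-ol
Product: 4 (Z)-triethyl[(3-iodo-2-methylprop-2-en-1-yl)oxy]silane
Conditions: TESCl, imidazole, CH2Cl2, 0 °C
Reagents that add atoms: chlorotriethylsilane CC[Si](Cl)(CC)CC
Why: Imidazole-promoted silylation masks the primary allylic alcohol (C3) as an ether that Pd(0) does not ionise and that can later be oxidised directly to the aldehyde.

Step 3
Reactants: 5 3-(trimethylsilyl)prop-2-ynal
Product: 7 (R)-5-methylhex-5-en-1-yn-3-ol, via TMS-alkynol 6 (not isolated)
Conditions: (+)-Ipc2BOMe, 2-methylallylMgCl, Et2O, −78 °C → rt; then 5, −78 °C; NaOH, H2O2; then K2CO3, MeOH, rt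
Reagents that add atoms: 2-methylallylmagnesium chloride C=C(C)C[Mg]Cl
Why: Brown asymmetric methallylboration through a closed chair transition state, the (+)-Ipc2B reagent adding to the Re face of the ynal, should set C8 as (R); the basic oxidative work-up followed by methanolic carbonate removes the alkynyl silane.

Step 4
Reactants: 7 (R)-5-methylhex-5-en-1-yn-3-ol
Product: 8 (R)-tert-butyldimethyl[(5-methylhex-5-en-1-yn-3-yl)oxy]silane
Conditions: TBSCl, imidazole, DMF, rt
Reagents that add atoms: tert-butyldimethylsilyl chloride CC(C)(C)[Si](C)(C)Cl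
Why: Standard silylation gives a bulky C8 silyl ether that serves as the stereocontrol element in step 6 and is inert to Pd(0).

Step 5
Reactants: 8 (R)-tert-butyldimethyl[(5-methylhex-5-en-1-yn-3-yl)oxy]silane; 4 (Z)-triethyl[(3-iodo-2-methylprop-2-en-1-yl)oxy]silane
Product: 11 (2Z,4E,6R)-6-(tert-butyldimethylsilyloxy)-2,8-dimethyl-1-(triethylsilyloxy)nona-2,4,8-triene, via alkenylzirconocene 9 (not isolated), via alkenylzinc chloride 10 (not isolated)
Conditions: Cp2Zr(H)Cl (Schwartz reagent), THF, rt; ZnCl2, 0 °C; then 4, Pd(PPh3)4 (5 mol%), rt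
Reagents that add atoms: none
Why: syn-Hydrozirconation of the terminal alkyne (faster than that of the 1,1-disubstituted alkene) gives the (E)-alkenylmetal, and transmetalation to zinc followed by Negishi coupling proceeds with retention at both sp2 carbons to give the (4Z,6E)-diene (germacrane numbering).

Step 6
Reactants: 11 (2Z,4E,6R)-6-(tert-butyldimethylsilyloxy)-2,8-dimethyl-1-(triethylsilyloxy)nona-2,4,8-triene; 12 2-bromoacrylic acid
Product: 13 (4S,5R)-4-[(1R)-1-(tert-butyldimethylsilyloxy)-3-methylbut-3-en-1-yl]-3-methylidene-5-[(1Z)-2-methyl-3-(triethylsilyloxy)prop-1-en-1-yl]oxolan-2-one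
Conditions: Pd(OAc)2 (10 mol%), n-Bu4NCl, Na2CO3, DMF, 80 °C, slow addition of 12
Reagents that add atoms: none
Why: Oxidative addition of Pd(0) into the C–Br bond of 12 gives an α-carboxyvinylpalladium(II) species that adds syn across C6=C7, the vinyl carbon going to the less substituted diene terminus C7 and palladium to C6, where it is held as a π-allyl complex over C4–C5–C6; the pendant carboxylate then forms the O–C6 bond and releases Pd(0), a net (3+2) annulation. The closest known reaction type is the Larock heteroannulation of 1,3-dienes by organic halides that carry a carboxylic acid. The lactone closes in a 5-exo mode, by C–O bond formation from a six-membered palladacycle on the palladium-bearing face. C7 is set by substrate control from C8 (Felkin–Anh-type): insertion should occur on the diene face anti to the C8–OTBS bond with C8–H in the inside position, and C6 follows because syn carbopalladation plus same-face C–O formation translates the (E)-geometry of C6=C7 into the trans lactone. The step needs chemoselectivity for the conjugated diene over the isolated 1,1-disubstituted alkene and over the product methylene lactone (the diene binds and inserts fastest, and 12 is kept at low concentration), regioselectivity for C7 over the fully substituted C4, and retention of the cis C4=C5 geometry, which holds as long as intramolecular C–O closure is faster than isomerisation of the allyl complex through its tertiary σ-C4 form.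

Step 7
Reactants: 13 the bis-silylated methylene lactone
Product: 14 (4S,5R)-4-[(1R)-1-(tert-butyldimethylsilyloxy)-3-methylbut-3-en-1-yl]-3-methylidene-5-[(1Z)-2-methyl-3-oxoprop-1-en-1-yl]oxolan-2-one
Conditions: (COCl)2, DMSO, CH2Cl2, −78 → −30 °C; Et3N
Reagents that add atoms: none
Why: Under Swern conditions chlorodimethylsulfonium chloride cleaves the primary triethylsilyl ether and the alkoxysulfonium ion collapses to the aldehyde (direct oxidative desilylation), leaving the secondary TBS ether untouched; the low temperature and absence of acid should preserve the (Z)-enal.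

Step 8
Reactants: 14 the (Z)-enal
Product: 15 (4S,5R)-4-[(1R)-1-(tert-butyldimethylsilyloxy)-3-methylbut-3-en-1-yl]-5-[(1Z,3S)-3-hydroxy-2-methylhexa-1,5-dien-1-yl]-3-methylidene-oxolan-2-one
Conditions: allylB(pin), (S)-TRIP phosphoric acid (5 mol%), 4 Å MS, toluene, −30 °C
Reagents that add atoms: allylboronic acid pinacol ester C=CCB1OC(C)(C)C(C)(C)O1
Why: Chiral phosphoric acid-catalysed allylboration through a chair six-membered transition state sets C3 as (S) under catalyst control (the catalyst enantiomer is chosen for Si-face delivery), and the neutral conditions spare the methylene lactone.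

Step 9
Reactants: 15 the C3 homoallylic alcohol; 16 (R)-2-methylbutanoic acid
Product: 17 the C3 (2R)-2-methylbutanoate of 15
Conditions: DCC, DMAP (cat.), CH2Cl2, 0 °C → rt
Reagents that add atoms: none
Why: Steglich esterification acylates the allylic alcohol without touching the stereocentre of the acid, whose α-hydrogen is not activated toward enolisation under these conditions.

Step 10
Reactants: 17 the C3 ester with allyl and methallyl termini
Product: 18 (1(10)Z,3S,4Z,6R,7S,8R)-8-(tert-butyldimethylsilyloxy)-3-[(2R)-2-methylbutanoyloxy]germacra-1(10),4,11(13)-trien-12,6-olide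
Conditions: Grubbs II (10 mol%), toluene (1 mM), 80 °C
Reagents that add atoms: none
Why: In this ring-closing metathesis ruthenium loads on the monosubstituted C1 alkene and closes onto the methallyl group to form C1=C10; the ring-cis (Z) alkene is expected as the less strained cis,cis-cyclodeca-1,5-diene, and the methylene lactone cannot close intramolecularly because that would give a bridgehead alkene.

Step 11
Reactants: 18 the silylated macrocycle
Product: 19 (1(10)Z,3S,4Z,6R,7R,8R)-8-hydroxy-3-[(2R)-2-methylbutanoyloxy]germacra-1(10),4,11(13)-trien-12,6-olide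
Conditions: HF·pyridine, THF, 0 °C → rt
Reagents that add atoms: none
Why: Fluoride-mediated desilylation under weakly acidic conditions frees the C8 hydroxyl without ester cleavage or translactonisation to O8.

Step 12
Reactants: 19 the C8 alcohol
Product: 20 (1R,3S,4Z,6R,7R,8R,10S)-1,10-epoxy-8-hydroxy-3-[(2R)-2-methylbutanoyloxy]germacra-4,11(13)-dien-12,6-olide
Conditions: VO(acac)2 (5 mol%), t-BuOOH, CH2Cl2, 0 °C
Reagents that add atoms: tert-butyl hydroperoxide CC(C)(C)OO
Why: In this hydroxyl-directed vanadium epoxidation the C8 vanadate delivers oxygen to the homoallylic C1=C10 alkene on the face of the C8–O bond, which sets C1 and C10; C4=C5 is deactivated by two allylic acyloxy groups and the conjugated alkenes are inert.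

Step 13
Reactants: 20 the epoxy alcohol; 21 angelic acid
Product: 23 CNP0108431.1 (target), via mixed anhydride 22 (not isolated)
Conditions: 2,4,6-trichlorobenzoyl chloride, Et3N, toluene, rt; then 20, 80 °C
Reagents that add atoms: none
Why: Yamaguchi esterification through the mixed anhydride transfers the angeloyl group to the hindered C8 hydroxyl without nucleophilic catalyst, conditions that should avoid Z → E isomerisation to the tiglate.

Compound list
1 | prop-2-yn-1-ol (propargyl alcohol) | C#CCO | starting material
2 | 4-methyl-2,5-dihydro-1,2-oxamagnesole (cyclic (Z)-alkenylmagnesium alkoxide) | CC1=C[Mg]OC1 | intermediate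
3 | (Z)-3-iodo-2-methylprop-2-en-1-ol | OC/C(C)=C\I | intermediate
4 | (Z)-triethyl[(3-iodo-2-methylprop-2-en-1-yl)oxy]silane | CC[Si](CC)(CC)OC/C(C)=C\I | intermediate
5 | 3-(trimethylsilyl)prop-2-ynal | C[Si](C)(C)C#CC=O | starting material
6 | (R)-5-methyl-1-(trimethylsilyl)hex-5-en-1-yn-3-ol | C[Si](C)(C)C#C[C@H](O)CC(C)=C | intermediate
7 | (R)-5-methylhex-5-en-1-yn-3-ol | C#C[C@H](O)CC(C)=C | intermediate
8 | (R)-tert-butyldimethyl[(5-methylhex-5-en-1-yn-3-yl)oxy]silane | C#C[C@H](O[Si](C)(C)C(C)(C)C)CC(C)=C | intermediate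
9 | chloro[(1E,3R)-3-(tert-butyldimethylsilyloxy)-5-methylhexa-1,5-dien-1-yl]zirconocene | Cl[Zr](C1C=CC=C1)(C1C=CC=C1)/C=C/[C@H](O[Si](C)(C)C(C)(C)C)CC(C)=C | intermediate
10 | [(1E,3R)-3-(tert-butyldimethylsilyloxy)-5-methylhexa-1,5-dien-1-yl]zinc chloride | Cl[Zn]/C=C/[C@H](O[Si](C)(C)C(C)(C)C)CC(C)=C | intermediate
11 | (2Z,4E,6R)-6-(tert-butyldimethylsilyloxy)-2,8-dimethyl-1-(triethylsilyloxy)nona-2,4,8-triene | CC[Si](CC)(CC)OC/C(C)=C\C=C\[C@H](O[Si](C)(C)C(C)(C)C)CC(C)=C | intermediate
12 | 2-bromoacrylic acid | C=C(Br)C(=O)O | starting material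
13 | (4S,5R)-4-[(1R)-1-(tert-butyldimethylsilyloxy)-3-methylbut-3-en-1-yl]-3-methylidene-5-[(1Z)-2-methyl-3-(triethylsilyloxy)prop-1-en-1-yl]oxolan-2-one | C=C1C(=O)O[C@H](/C=C(/C)CO[Si](CC)(CC)CC)[C@H]1[C@H](O[Si](C)(C)C(C)(C)C)CC(C)=C | intermediate
14 | (4S,5R)-4-[(1R)-1-(tert-butyldimethylsilyloxy)-3-methylbut-3-en-1-yl]-3-methylidene-5-[(1Z)-2-methyl-3-oxoprop-1-en-1-yl]oxolan-2-one | C=C1C(=O)O[C@H](/C=C(/C)C=O)[C@H]1[C@H](O[Si](C)(C)C(C)(C)C)CC(C)=C | intermediate
15 | (4S,5R)-4-[(1R)-1-(tert-butyldimethylsilyloxy)-3-methylbut-3-en-1-yl]-5-[(1Z,3S)-3-hydroxy-2-methylhexa-1,5-dien-1-yl]-3-methylidene-oxolan-2-one | C=C1C(=O)O[C@H](/C=C(/C)[C@@H](O)CC=C)[C@H]1[C@H](O[Si](C)(C)C(C)(C)C)CC(C)=C | intermediate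
16 | (R)-2-methylbutanoic acid | CC[C@@H](C)C(=O)O | starting material
17 | (2R)-2-methylbutanoate of 15 at the C3 hydroxyl | C=C1C(=O)O[C@H](/C=C(/C)[C@@H](OC(=O)[C@H](C)CC)CC=C)[C@H]1[C@H](O[Si](C)(C)C(C)(C)C)CC(C)=C | intermediate
18 | (1(10)Z,3S,4Z,6R,7S,8R)-8-(tert-butyldimethylsilyloxy)-3-[(2R)-2-methylbutanoyloxy]germacra-1(10),4,11(13)-trien-12,6-olide | C=C1C(=O)O[C@@H]2/C=C(/C)[C@@H](OC(=O)[C@H](C)CC)C/C=C(/C)C[C@@H](O[Si](C)(C)C(C)(C)C)[C@@H]12 | intermediate
19 | (1(10)Z,3S,4Z,6R,7R,8R)-8-hydroxy-3-[(2R)-2-methylbutanoyloxy]germacra-1(10),4,11(13)-trien-12,6-olide | C=C1C(=O)O[C@@H]2/C=C(/C)[C@@H](OC(=O)[C@H](C)CC)C/C=C(/C)C[C@@H](O)[C@@H]12 | intermediate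
20 | (1R,3S,4Z,6R,7R,8R,10S)-1,10-epoxy-8-hydroxy-3-[(2R)-2-methylbutanoyloxy]germacra-4,11(13)-dien-12,6-olide | C=C1C(=O)O[C@@H]2/C=C(/C)[C@@H](OC(=O)[C@H](C)CC)C[C@H]3O[C@@]3(C)C[C@@H](O)[C@@H]12 | intermediate
21 | angelic acid ((Z)-2-methylbut-2-enoic acid) | C/C=C(/C)C(=O)O | starting material
22 | angelic 2,4,6-trichlorobenzoic anhydride | C/C=C(/C)C(=O)OC(=O)c1c(Cl)cc(Cl)cc1Cl | intermediate
23 | CNP0108431.1: (1R,3S,4Z,6R,7R,8R,10S)-8-angeloyloxy-1,10-epoxy-3-[(2R)-2-methylbutanoyloxy]germacra-4,11(13)-dien-12,6-olide | C=C1C(=O)O[C@@H]2/C=C(/C)[C@@H](OC(=O)[C@H](C)CC)C[C@H]3O[C@@]3(C)C[C@@H](OC(=O)/C(C)=C\C)[C@@H]12 | target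

Total step count: 13. Longest linear sequence: 11 steps (steps 1, 2, 5–13 or steps 3, 4, 5–13).

Steps most likely to fail

Step 6. The vinylpalladium may insert into the wrong π-bond or the wrong diene face (poor facial selectivity at C7 relative to C8), or the allyl complex may isomerise before closure and erode the cis C4=C5 geometry. Fallback: the same two bonds are made by a radical-polar sequence setting out from 11. Mn(OAc)3/Cu(OAc)2-mediated oxidative addition of malonic acid (AcOH–KOAc, 40 °C) adds the malonyl radical to C7 of the diene; the allyl radical is oxidised and the carboxyl closes on C6 to give the trans α-carboxy lactone F1. Decarboxylative Mannich methylenation (aqueous CH2O, Et2NH, NaOAc/AcOH) then comes back to the route at 13.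

Step 10. Intermolecular metathesis (including through the methylene lactone) may outrun closure of the strained ten-membered ring, or the ring may close to the trans C1=C10 alkene. Fallback: setting out from 17, the methylene lactone is masked by conjugate addition of dimethylamine to give the amino lactone F2. Ring-closing metathesis of its camphorsulfonate salt gives the macrocyclic amine F3, N-methylation with MeI gives the methiodide F4, and elimination with NaHCO3 restores the exocyclic alkene and comes back to the route at 18.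

Step 12. Oxygen delivery may occur with poor facial selectivity, or the vanadate may instead oxidise the carbinol or reach C4=C5. Fallback: setting out from 19, the hydroxyl is first angeloylated with the mixed anhydride 22 to give the diester F5. The C1=C10 alkene is then epoxidised under reagent control (Shi epoxidation, with the ketone enantiomer that matches the required face, Oxone, buffered at 0 °C), which comes back to the route at 23.

Further compounds
F1 | step 6 | α-carboxy lactone (13 with CH(CO2H) in place of C=CH2 at C11; epimers at C11) | OC(=O)C1C(=O)O[C@H](/C=C(/C)CO[Si](CC)(CC)CC)[C@H]1[C@H](O[Si](C)(C)C(C)(C)C)CC(C)=C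
F2 | step 10 | dimethylamine adduct of 17 (11-(dimethylaminomethyl) lactone; C11 configuration not controlled) | CN(C)CC1C(=O)O[C@H](/C=C(/C)[C@@H](OC(=O)[C@H](C)CC)CC=C)[C@H]1[C@H](O[Si](C)(C)C(C)(C)C)CC(C)=C
F3 | step 10 | macrocyclic amine (13-dimethylamino-11,13-dihydro derivative of 18) | CN(C)CC1C(=O)O[C@@H]2/C=C(/C)[C@@H](OC(=O)[C@H](C)CC)C/C=C(/C)C[C@@H](O[Si](C)(C)C(C)(C)C)[C@@H]12
F4 | step 10 | methiodide of F3 | C[N+](C)(C)CC1C(=O)O[C@@H]2/C=C(/C)[C@@H](OC(=O)[C@H](C)CC)C/C=C(/C)C[C@@H](O[Si](C)(C)C(C)(C)C)[C@@H]12.[I-]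
F5 | step 12 | (1(10)Z,3S,4Z,6R,7R,8R)-8-angeloyloxy-3-[(2R)-2-methylbutanoyloxy]germacra-1(10),4,11(13)-trien-12,6-olide | C=C1C(=O)O[C@@H]2/C=C(/C)[C@@H](OC(=O)[C@H](C)CC)C/C=C(/C)C[C@@H](OC(=O)/C(C)=C\C)[C@@H]12
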